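**Plan**

- Each outer ring is numbered C1 (butyryl), C2–O, C3 (methyl), C4–O, C5 (bridge CH2), C6–O. The retrosynthesis first cuts the five O–alkyl bonds of a penta-ether, then in each outer ring the bonds C1–C2 and C5–C6.
- The feature that allows this: three oxygens (C2, C4, C6) alternate with three carbons. C1 with its butyryl group and C6–O is the push-pull alkyne 1-ethoxyhex-1-yn-3-one. C2(O)–C3(Me)–C4(O)–C5 is a 1-methoxy-1,3-bis(silyloxy)diene hung on the central ring through the bridge carbon.
- The diene arms go back to β-keto esters, cut between the bridge carbon and its neighbour into 2,4,6-trimethoxybenzene-1,3-dicarbaldehyde and the dianion of methyl 2-methylacetoacetate. The central butyryl group is cut as a Friedel–Crafts bond.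
- Forward: the central ring is completed first (diformylation, chain extension, deoxygenation, acylation, silylation). Both outer rings then close in one operation, and a global dealkylation ends the route.
- Stereochemistry: the target has no stereocentre; transient centres are formed without control and erased.

Key step: step 8

Remark: 5, 6, 8 and 15 are diastereomer mixtures at centres that do not matter and are written without descriptors. The double-bond geometries given for 9 and 10 are the expected major ones and do not affect the outcome. N-Methoxy-N-methylbutanamide (12) is taken as a purchased reagent.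

**Route**

Step 1
Reactants: 1 1,3,5-trimethoxybenzene
Product: 2 2,4,6-trimethoxybenzene-1,3-dicarbaldehyde
Conditions: Cl2CHOMe (3 equiv), TiCl4 (4 equiv), CH2Cl2, 0 → 20 °C; then ice-water
Reagents that add atoms: dichloromethyl methyl ether COC(Cl)Cl; water O
Why: Rieche formylation, an electrophilic aromatic substitution in which every free position is ortho, ortho and para to the three methoxy groups, so a second formyl group should still enter while the last position, deactivated by two carbonyl groups, stays C–H.

Step 2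
Reactants: 2 2,4,6-trimethoxybenzene-1,3-dicarbaldehyde; 3 methyl 2-methyl-3-oxobutanoate
Product: 5 dimethyl 5,5'-(2,4,6-trimethoxy-1,3-phenylene)bis(5-hydroxy-2-methyl-3-oxopentanoate), via sodium lithium dianion 4 (not isolated)
Conditions: 3 (2.4 equiv), NaH, THF, 0 °C; n-BuLi, 0 °C; then 2, −78 → −20 °C; aq. NH4Cl
Reagents that add atoms: none
Why: Aldol addition of an acetoacetate dianion, whose terminal carbanion is far more nucleophilic than the inner enolate and should add to both non-enolisable aldehydes; the carbinol and α-carbon stereocentres arise without control and are all removed in steps 3, 5 and 6.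

Step 3
Reactants: 5 dimethyl 5,5'-(2,4,6-trimethoxy-1,3-phenylene)bis(5-hydroxy-2-methyl-3-oxopentanoate)
Product: 6 dimethyl 5,5'-(2,4,6-trimethoxy-1,3-phenylene)bis(2-methyl-3-oxopentanoate)
Conditions: Et3SiH (6 equiv), CF3CO2H, CH2Cl2, 0 °C
Reagents that add atoms: none
Why: Ionic hydrogenation: the acid ionises the benzylic alcohols, whose cations are stabilised by two ortho and one para methoxy group, and the excess silane should deliver hydride faster than the free ring position of another molecule can capture the cation, while the weakly basic β-keto esters are not reduced.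

Step 4
Reactants: 6 dimethyl 5,5'-(2,4,6-trimethoxy-1,3-phenylene)bis(2-methyl-3-oxopentanoate); 7 butanoyl chloride
Product: 8 dimethyl 5,5'-(5-butanoyl-2,4,6-trimethoxy-1,3-phenylene)bis(2-methyl-3-oxopentanoate)
Conditions: TiCl4 (3.5 equiv), CH2Cl2, −20 → 0 °C; then 1 M HCl
Reagents that add atoms: none
Why: Friedel–Crafts acylation at the only unsubstituted ring carbon, which is activated by all three methoxy groups, while the two β-keto esters are held as unreactive TiCl4 chelates (hence the excess of TiCl4); placing the ketone now spares the later polyphenol a Lewis-acid acylation.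

Step 5
Reactants: 8 dimethyl 5,5'-(5-butanoyl-2,4,6-trimethoxy-1,3-phenylene)bis(2-methyl-3-oxopentanoate)
Product: 9 dimethyl (2Z,2'Z)-5,5'-(5-butanoyl-2,4,6-trimethoxy-1,3-phenylene)bis[2-methyl-3-(trimethylsilyloxy)pent-2-enoate]
Conditions: TMSCl, Et3N, toluene, 20 °C; filtration under argon
Reagents that add atoms: chlorotrimethylsilane C[Si](C)(C)Cl
Why: Soft enolisation and O-silylation of the β-keto esters, the first stage of the standard two-stage preparation of 1-alkoxy-1,3-bis(silyloxy)dienes; the aryl ketone, shielded by two ortho methoxy groups and far less acidic, should not react with this weak base.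

Step 6
Reactants: 9 dimethyl (2Z,2'Z)-5,5'-(5-butanoyl-2,4,6-trimethoxy-1,3-phenylene)bis[2-methyl-3-(trimethylsilyloxy)pent-2-enoate]
Product: 10 1-[(1Z)-1-(trimethylsilyloxy)but-1-enyl]-3,5-bis[(2Z,4Z)-5-methoxy-4-methyl-3,5-bis(trimethylsilyloxy)penta-2,4-dienyl]-2,4,6-trimethoxybenzene
Conditions: LiN(iPr)2 (3.6 equiv), THF, −78 °C; TMSCl, −78 → 20 °C; pentane, filtration under argon
Reagents that add atoms: chlorotrimethylsilane C[Si](C)(C)Cl
Why: Kinetic γ-deprotonation of each silyloxy enoate and O-silylation of the ester dienolate gives the silyl ketene acetal dienes; the aryl ketone is enolised as well and carried as its silyl enol ether, a protection in passing that is undone in the work-up of step 8, so incomplete silylation at that site would converge on the same product.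

Step 7
Reactants: 11 ethoxyethyne; 12 N-methoxy-N-methylbutanamide
Product: 14 1-ethoxyhex-1-yn-3-one, via lithium ethoxyacetylide 13 (not isolated)
Conditions: n-BuLi, THF, −78 °C; then 12, −78 → −20 °C; cold aq. NH4Cl
Reagents that add atoms: none
Why: Weinreb ketone synthesis: the lithium acetylide adds once to the N-methoxy-N-methylamide and the chelated tetrahedral intermediate survives until the cold quench, which prevents over-addition and keeps the acid-sensitive ynol ether intact.

Step 8
Reactants: 10 1-[(1Z)-1-(trimethylsilyloxy)but-1-enyl]-3,5-bis[(2Z,4Z)-5-methoxy-4-methyl-3,5-bis(trimethylsilyloxy)penta-2,4-dienyl]-2,4,6-trimethoxybenzene; 14 1-ethoxyhex-1-yn-3-one (2.5 equiv)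
Product: 16 1-[3,5-bis[(3-butanoyl-2-ethoxy-4,6-dihydroxy-5-methylphenyl)methyl]-2,4,6-trimethoxyphenyl]butan-1-one, via bis-cycloadduct 15 (not isolated)
Conditions: toluene, 0 → 60 °C; then 1 M HCl, THF, 20 °C
Reagents that add atoms: none
Why: Each 1-methoxy-1,3-bis(trimethylsilyloxy)diene arm of 10 adds to the push-pull alkyne 14 in a normal-electron-demand [4+2] cycloaddition (or its stepwise equivalent, a vinylogous Mukaiyama–Michael addition followed by closure of the allenolate carbon onto the ketene acetal carbon); the closest known reaction type is the Diels–Alder benzannulation of 1-alkoxy-1,3-bis(silyloxy)dienes with acetylenic ketones and esters. Each outer ring closes in this intermolecular six-membered annulation through the two new bonds C5–C6 (diene CH terminus to the ethoxy-bearing alkyne carbon) and C1–C2 (ketene acetal carbon to the acyl-bearing alkyne carbon), giving bis-cycloadduct 15. In the acidic work-up the mixed silyl methyl ketal at C2 collapses with loss of methanol and the cyclohexadienone enolises through the C5–H, so both outer rings become aromatic; the silyl ethers, including the bystander aryl silyl enol ether, are hydrolysed. The sp3 centres of 15 form without control and are erased, so no stereocentre has to be set. The only selectivity needed is regiochemical and is secured by matched polarisation: the largest HOMO coefficient of the diene lies at the bridge-bearing terminus and the largest LUMO coefficient of 14 at the alkyne carbon β to the ketone, while the C3 methyl group blocks the competing [3+3] mode through the central diene carbon, which could not aromatise.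

Step 9
Reactants: 16 1-[3,5-bis[(3-butanoyl-2-ethoxy-4,6-dihydroxy-5-methylphenyl)methyl]-2,4,6-trimethoxyphenyl]butan-1-one
Product: 17 1-[3,5-bis[(3-butanoyl-2,4,6-trihydroxy-5-methylphenyl)methyl]-2,4,6-trihydroxyphenyl]butan-1-one
Conditions: BBr3 (excess), CH2Cl2, −78 → 20 °C; then ice-water
Reagents that add atoms: none
Why: Lewis-acid ether cleavage with BBr3 (boron coordinates the ether oxygen, bromide attacks the alkyl group) should remove the three methyl and two ethyl groups, all of which sit ortho or para to a ketone or are twisted out of the ring plane by two neighbours, while aryl ketones and diarylmethane bridges are normally retained.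

**Compound list**

1 | 1,3,5-trimethoxybenzene | COc1cc(OC)cc(OC)c1 | starting material
2 | 2,4,6-trimethoxybenzene-1,3-dicarbaldehyde | COc1cc(OC)c(C=O)c(OC)c1C=O | intermediate
3 | methyl 2-methyl-3-oxobutanoate | COC(=O)C(C)C(C)=O | starting material
4 | sodium lithium dianion of methyl 2-methyl-3-oxobutanoate (not isolated) | COC(=O)[C-](C)C(=O)[CH2-].[Na+].[Li+] | intermediate
5 | dimethyl 5,5'-(2,4,6-trimethoxy-1,3-phenylene)bis(5-hydroxy-2-methyl-3-oxopentanoate), mixture of diastereomers | COc1cc(OC)c(C(O)CC(=O)C(C)C(=O)OC)c(OC)c1C(O)CC(=O)C(C)C(=O)OC | intermediate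
6 | dimethyl 5,5'-(2,4,6-trimethoxy-1,3-phenylene)bis(2-methyl-3-oxopentanoate), mixture of diastereomers | COc1cc(OC)c(CCC(=O)C(C)C(=O)OC)c(OC)c1CCC(=O)C(C)C(=O)OC | intermediate
7 | butanoyl chloride | CCCC(=O)Cl | starting material
8 | dimethyl 5,5'-(5-butanoyl-2,4,6-trimethoxy-1,3-phenylene)bis(2-methyl-3-oxopentanoate), mixture of diastereomers | CCCC(=O)c1c(OC)c(CCC(=O)C(C)C(=O)OC)c(OC)c(CCC(=O)C(C)C(=O)OC)c1OC | intermediate
9 | dimethyl (2Z,2'Z)-5,5'-(5-butanoyl-2,4,6-trimethoxy-1,3-phenylene)bis[2-methyl-3-(trimethylsilyloxy)pent-2-enoate] | CCCC(=O)c1c(OC)c(CC/C(O[Si](C)(C)C)=C(\C)C(=O)OC)c(OC)c(CC/C(O[Si](C)(C)C)=C(\C)C(=O)OC)c1OC | intermediate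
10 | 1-[(1Z)-1-(trimethylsilyloxy)but-1-enyl]-3,5-bis[(2Z,4Z)-5-methoxy-4-methyl-3,5-bis(trimethylsilyloxy)penta-2,4-dienyl]-2,4,6-trimethoxybenzene | CC/C=C(\O[Si](C)(C)C)c1c(OC)c(C/C=C(O[Si](C)(C)C)/C(C)=C(/OC)O[Si](C)(C)C)c(OC)c(C/C=C(O[Si](C)(C)C)/C(C)=C(/OC)O[Si](C)(C)C)c1OC | intermediate
11 | ethoxyethyne | CCOC#C | starting material
12 | N-methoxy-N-methylbutanamide | CCCC(=O)N(C)OC | starting material
13 | lithium ethoxyacetylide (not isolated) | [Li]C#COCC | intermediate
14 | 1-ethoxyhex-1-yn-3-one | CCCC(=O)C#COCC | intermediate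
15 | 1-[(1Z)-1-(trimethylsilyloxy)but-1-enyl]-3,5-bis[[3-butanoyl-2-ethoxy-4-methoxy-5-methyl-4,6-bis(trimethylsilyloxy)cyclohexa-2,5-dien-1-yl]methyl]-2,4,6-trimethoxybenzene, mixture of diastereomers (not isolated) | CC/C=C(\O[Si](C)(C)C)c1c(OC)c(CC2C(OCC)=C(C(=O)CCC)C(OC)(O[Si](C)(C)C)C(C)=C2O[Si](C)(C)C)c(OC)c(CC2C(OCC)=C(C(=O)CCC)C(OC)(O[Si](C)(C)C)C(C)=C2O[Si](C)(C)C)c1OC | intermediate
16 | 1-[3,5-bis[(3-butanoyl-2-ethoxy-4,6-dihydroxy-5-methylphenyl)methyl]-2,4,6-trimethoxyphenyl]butan-1-one | CCCC(=O)c1c(OC)c(Cc2c(OCC)c(C(=O)CCC)c(O)c(C)c2O)c(OC)c(Cc2c(OCC)c(C(=O)CCC)c(O)c(C)c2O)c1OC | intermediate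
17 | 1-[3,5-bis[(3-butanoyl-2,4,6-trihydroxy-5-methylphenyl)methyl]-2,4,6-trihydroxyphenyl]butan-1-one | CCCC(=O)c1c(O)c(C)c(O)c(Cc2c(O)c(Cc3c(O)c(C)c(O)c(C(=O)CCC)c3O)c(O)c(C(=O)CCC)c2O)c1O | target

**Step count and risks**

Total: 9 steps. Longest linear sequence: 8 steps (steps 1–6, 8 and 9 from 1); step 7 is a one-step side branch.

Steps most likely to fail:

1. Step 8. The ethoxy donor lowers the electrophilicity of the alkyne, so the cycloaddition may be slower than protodesilylation of the dienes or thermal breakdown of the ynol ether, and ring closure may stall after the first C–C bond on one arm. The fallback gives up ring construction and attaches preformed outer rings; it sets out from 2 and 7 and returns to the route at 17. Reduction of 2 with NaBH4 (MeOH–THF, 0 °C) would give 2,4-bis(hydroxymethyl)-1,3,5-trimethoxybenzene F1. Friedel–Crafts acylation of commercial 2-methylbenzene-1,3,5-triol with 7 (AlCl3, nitrobenzene–CH2Cl2) would give 1-(2,4,6-trihydroxy-3-methylphenyl)butan-1-one F2. Catalytic TsOH in MeCN would ionise the benzylic alcohols of F1, added slowly to an excess of F2, and the cations should alkylate the single free ring carbon of F2 to give 2,4-bis[(3-butanoyl-2,4,6-trihydroxy-5-methylphenyl)methyl]-1,3,5-trimethoxybenzene F3. Friedel–Crafts butyrylation of the last free carbon of the central ring (7, TiCl4, CH2Cl2) would give 1-[3,5-bis[(3-butanoyl-2,4,6-trihydroxy-5-methylphenyl)methyl]-2,4,6-trimethoxyphenyl]butan-1-one F4, and BBr3 as in step 9 would deliver 17.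

2. Step 6. Three enolisations must go to completion in one flask, the aryl ketone competes with the two enoates for base, and partial hydrolysis of the five silyl groups during isolation would leave mixed mono- and bis-dienes. The fallback keeps the ketone out of the diene by postponing the acylation; it sets out from 6 and returns at 16. Silylation of 6 as in step 5 would give dimethyl (2Z,2'Z)-5,5'-(2,4,6-trimethoxy-1,3-phenylene)bis[2-methyl-3-(trimethylsilyloxy)pent-2-enoate] F5. Treatment as in step 6 with two enolisations only would give 2,4-bis[(2Z,4Z)-5-methoxy-4-methyl-3,5-bis(trimethylsilyloxy)penta-2,4-dienyl]-1,3,5-trimethoxybenzene F6. Cycloaddition with 14 under the conditions of step 8 would pass through 2,4-bis[[3-butanoyl-2-ethoxy-4-methoxy-5-methyl-4,6-bis(trimethylsilyloxy)cyclohexa-2,5-dien-1-yl]methyl]-1,3,5-trimethoxybenzene F7 and give, after the acidic work-up, 2,4-bis[(3-butanoyl-2-ethoxy-4,6-dihydroxy-5-methylphenyl)methyl]-1,3,5-trimethoxybenzene F8. Friedel–Crafts butyrylation of the one free carbon of the central ring (7, TiCl4, CH2Cl2, −20 °C) would then give 16.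

3. Step 9. While the slower ethyl ether cleavage is driven to completion, the acid formed may protonate the electron-rich rings at the bridge-bearing carbons and cut or scramble the methylene bridges. If the bridges do not survive ether cleavage, the ethers must be absent when the bridges exist. This last resort therefore leaves the benzannulation aside; it sets out from 7 and returns at 17. Friedel–Crafts acylation of commercial benzene-1,3,5-triol with 7 (AlCl3, nitrobenzene) would give 1-(2,4,6-trihydroxyphenyl)butan-1-one F9. A double Mannich reaction (aqueous Me2NH, aqueous CH2O, EtOH, 20 °C) would give 1-[3,5-bis[(dimethylamino)methyl]-2,4,6-trihydroxyphenyl]butan-1-one F10. Heating F10 with two equivalents of F2 (dioxane, 100 °C) should expel dimethylamine, and each ortho-quinone methide would be trapped at the free ring carbon of F2 to give 17 without any protecting group.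

**Further compounds**

F1 | step 8 | 2,4-bis(hydroxymethyl)-1,3,5-trimethoxybenzene | COc1cc(OC)c(CO)c(OC)c1CO
F2 | step 8 | 1-(2,4,6-trihydroxy-3-methylphenyl)butan-1-one | CCCC(=O)c1c(O)cc(O)c(C)c1O
F3 | step 8 | 2,4-bis[(3-butanoyl-2,4,6-trihydroxy-5-methylphenyl)methyl]-1,3,5-trimethoxybenzene | COc1cc(OC)c(Cc2c(O)c(C)c(O)c(C(=O)CCC)c2O)c(OC)c1Cc1c(O)c(C)c(O)c(C(=O)CCC)c1O
F4 | step 8 | 1-[3,5-bis[(3-butanoyl-2,4,6-trihydroxy-5-methylphenyl)methyl]-2,4,6-trimethoxyphenyl]butan-1-one | CCCC(=O)c1c(OC)c(Cc2c(O)c(C)c(O)c(C(=O)CCC)c2O)c(OC)c(Cc2c(O)c(C)c(O)c(C(=O)CCC)c2O)c1OC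
F5 | step 6 | dimethyl (2Z,2'Z)-5,5'-(2,4,6-trimethoxy-1,3-phenylene)bis[2-methyl-3-(trimethylsilyloxy)pent-2-enoate] | COc1cc(OC)c(CC/C(O[Si](C)(C)C)=C(\C)C(=O)OC)c(OC)c1CC/C(O[Si](C)(C)C)=C(\C)C(=O)OC
F6 | step 6 | 2,4-bis[(2Z,4Z)-5-methoxy-4-methyl-3,5-bis(trimethylsilyloxy)penta-2,4-dienyl]-1,3,5-trimethoxybenzene | COc1cc(OC)c(C/C=C(O[Si](C)(C)C)/C(C)=C(/OC)O[Si](C)(C)C)c(OC)c1C/C=C(O[Si](C)(C)C)/C(C)=C(/OC)O[Si](C)(C)C
F7 | step 6 | 2,4-bis[[3-butanoyl-2-ethoxy-4-methoxy-5-methyl-4,6-bis(trimethylsilyloxy)cyclohexa-2,5-dien-1-yl]methyl]-1,3,5-trimethoxybenzene, mixture of diastereomers | COc1cc(OC)c(CC2C(OCC)=C(C(=O)CCC)C(OC)(O[Si](C)(C)C)C(C)=C2O[Si](C)(C)C)c(OC)c1CC1C(OCC)=C(C(=O)CCC)C(OC)(O[Si](C)(C)C)C(C)=C1O[Si](C)(C)C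
F8 | step 6 | 2,4-bis[(3-butanoyl-2-ethoxy-4,6-dihydroxy-5-methylphenyl)methyl]-1,3,5-trimethoxybenzene | COc1cc(OC)c(Cc2c(OCC)c(C(=O)CCC)c(O)c(C)c2O)c(OC)c1Cc1c(OCC)c(C(=O)CCC)c(O)c(C)c1O
F9 | step 9 | 1-(2,4,6-trihydroxyphenyl)butan-1-one | CCCC(=O)c1c(O)cc(O)cc1O
F10 | step 9 | 1-[3,5-bis[(dimethylamino)methyl]-2,4,6-trihydroxyphenyl]butan-1-one | CCCC(=O)c1c(O)c(CN(C)C)c(O)c(CN(C)C)c1O
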